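At 20 h, when four flasks with different initiator charges are read, how much product can stand in them at most, and how much will?

in all of them: substrate 0.57 M; reagent 0.513 M

| charge | initiator | remark | time |
|---|---|---|---|
| Thursday's | 9.1 mM | run made earlier |  |
| Friday's | 82 mM | run made earlier |  |
| birch | 8.0 mM |  | 20 h |
| maple | 15 mM |  | 20 h |
| alder | 30 mM |  | 20 h |
| larch | 60 mM |  | 20 h |

- Thursday's (time / h: product / %): 1.50: 3.8; 3.00: 5.4; 6.00: 11.4; 10.0: 19.0; 20.0: 32.6
- Friday's (time / h: product / %): 2.00: 13.6; 5.00: 28.7; 10.0: 48.6; 15.0: 63.3; 20.0: 73.1

(each reading ± 1 percentage point)

- the numbers in the tables scatter by 1 percentage point (one standard deviation)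
- "hardly changes" means that all values lie within two and a half points (for a concentration: within two and a half percent of the largest)

* amount of product at the end, in percent of the substrate charged for birch, maple, alder, larch, in this order
* the course of these numbers from the first flask to the last (falls, then rises / hardly changes / rises all the way / falls all the way / rises, then falls)

Which charge runs out first? The reagent, since c(reagent) starts lower, at 0.513 M, than the 0.57 M of substrate, so I take it as the limiting reagent, assume one reagent per product, and write its balance as c(reagent) = 0.513 M − c(product), which gives a reagent ceiling on product of 90.0% of the substrate charged.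

Does that ceiling bend the curves before it is reached? I test this on Friday's run with the logarithm of substrate charged over substrate left, taken per hour: it reads 0.0666 /h at 10.0 h and 0.0657 /h at 20.0 h, although the balance takes the reagent left from 46.0% to 18.8% of its charge between those readings, so within the scatter these two readings of Friday's run stand level and show no sign of the reagent.

And the initiator? The same logarithm at 20 h reads 0.395 on Thursday and 1.31 on Friday, which makes the order in initiator a reading of 0.547, and scaling Thursday's value by it gives me 30.8%, 40.5%, 53.1% and 66.9%, a row that climbs from the first flask to the last.

Where is this weakest? At larch, the flask with the most initiator, yet by the balance larch keeps 25.6% of its reagent, more than the 18.8% at which Friday's reading per hour still stood level; a run whose reading per hour sagged at that reagent level would undo the reckoning.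

The forecast, slightly above mine in maple, gives 31%, 41%, 53.5% and 67%, a course that rises all the way, and says “the yield should rise throughout”.

The flasks give 32.1%, 41.4%, 53.6% and 67.2%: rises all the way.

    initiator → 2 initiating radical (k = 0.0101 /h)
    substrate + initiating radical → capped initiator + first chain carrier (k = 12800 /M/s)
    2 second chain carrier → ended chains (k = 3.30 × 10⁷ /M/s)
    substrate + second chain carrier → by-product + first chain carrier (k = 7.69 × 10⁵ /M/h)
    reagent + first chain carrier ⇌ product + second chain carrier (K = 3.83, k = 7.93 × 10⁵ /M/h)

Larch ends at 67.2% with 33% of its substrate left, and the ceiling of 90.0% turns that product into 25.3% of the reagent left, where the flask holds 25%. Maple, followed to 200 h, meets the ceiling with product at 90.0%, reagent at 0% and substrate at 8.81%.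

All runs are simulated with constants of no real substance; noise was put on by code.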